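**Plan**

- Retrosynthesis: (a) the C1 carbonyl is traced back to an allylic carbinol tied to the tertiary C5–OH in a cis-fused acetonide; (b) the side chain is cut between the carbinol carbon C1' and C2', giving a dodecyl nucleophile and an aldehyde on the quaternary carbon; (c) the C5–C1' bond is cut to a formyl cation equivalent and the α' carbon of a cyclopentenone.
- Forward: the five-membered ring is bought intact (D-ribose-derived enone 1). The quaternary carbon is made by alkylation, the original ketone becomes the acetoxy carbinol, the chain is joined by carbonyl addition, and the acetonide carbinol is oxidised last to the enone (net 1,3-carbonyl transposition).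
- Stereochemistry: C6a of 1 is the only inherited centre. It directs hydride 1,3-anti to set C4 (target numbering), re-closure of the acetonide defines C5, and the chain-joining step sets C1' by Felkin–Anh control.
- Feature that makes the key event possible: the formyl group stands on ring-fusion carbon C3a of the cis-fused cyclopenta[d][1,3]dioxole, flanked by C4 (acetoxy on the same face) and C6a (only hydrogen on that face), with O3 as the polar α-substituent.

Key step: step 6

Remark: 1, 9 (1.0 M in Et2O) and 1,3-dithian-2-ylium tetrafluoroborate are taken as purchased (the salt can otherwise be made beforehand from 1,3-dithiane and Ph3C BF4); bicycle numbering is O1, C2, O3, C3a, C4, C5, C6, C6a.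

Step 1
Reactants: 1 (3aR,6aR)-2,2-dimethyl-3a,6a-dihydro-4H-cyclopenta[d][1,3]dioxol-4-one
Product: 3 (3aR,6aR)-3a-(1,3-dithian-2-yl)-2,2-dimethyl-3a,6a-dihydro-4H-cyclopenta[d][1,3]dioxol-4-one, via trimethylsilyl dienol ether 2 (not isolated)
Conditions: LiN(SiMe3)2, Me3SiCl, THF, −78 °C; then 1,3-dithian-2-ylium BF4, CH2Cl2, −78 to −40 °C
Reagents that add atoms: chlorotrimethylsilane, C[Si](C)(C)Cl (silyl group of 2 only); 1,3-dithian-2-ylium tetrafluoroborate, [CH+]1SCCCS1.F[B-](F)(F)F (dithianyl group of 3)
Why: Kinetic deprotonation at C3a with in-situ O-silylation gives the 2-silyloxydiene, whose enol ether carbon C3a is alkylated by the dithienium cation (Mukaiyama-type SN1 alkylation of a silyl enol ether, well suited to fully substituted carbons); because the dioxolane can only stay cis-fused, the masked formyl group is forced onto the face opposite O3, which fixes the quaternary centre.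

Step 2
Reactants: 3 (3aR,6aR)-3a-(1,3-dithian-2-yl)-2,2-dimethyl-3a,6a-dihydro-4H-cyclopenta[d][1,3]dioxol-4-one
Product: 4 (4R,5R)-5-(1,3-dithian-2-yl)-4,5-dihydroxycyclopent-2-en-1-one
Conditions: TFA/H2O (4:1), 0 °C to rt
Reagents that add atoms: none
Why: Acid-catalysed hydrolysis of the isopropylidene acetal (dithioacetal and enone are stable to aqueous acid) uncovers the two syn hydroxyl groups on C4 and C5 that the next step needs as directing groups.

Step 3
Reactants: 4 (4R,5R)-5-(1,3-dithian-2-yl)-4,5-dihydroxycyclopent-2-en-1-one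
Product: 5 (1R,3R)-2-(1,3-dithian-2-yl)cyclopent-4-ene-1,2,3-triol
Conditions: Me4NBH(OAc)3, MeCN/AcOH (1:1), −40 to −20 °C
Reagents that add atoms: none
Why: Hydroxyl-directed Evans–Saksena reduction: the triacetoxyborohydride exchanges an acetate for the C4 (β) or C5 (α) hydroxyl and delivers hydride inside the molecule to the ketone face that carries these groups, so the new carbinol oxygen ends trans to both (1,3-anti), the enone double bond being spared because the reagent reduces only by internal delivery.

Step 4
Reactants: 5 (1R,3R)-2-(1,3-dithian-2-yl)cyclopent-4-ene-1,2,3-triol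
Product: 7 (3aR,4R,6aR)-3a-(1,3-dithian-2-yl)-2,2-dimethyl-4,6a-dihydro-3aH-cyclopenta[d][1,3]dioxol-4-yl acetate, via acetonide alcohol 6 (not isolated)
Conditions: Me2C(OMe)2, PPTS, acetone, rt; concentrate; Ac2O, Et3N, DMAP, CH2Cl2, 0 °C to rt
Reagents that add atoms: 2,2-dimethoxypropane, COC(C)(C)OC; acetic anhydride, CC(=O)OC(C)=O
Why: Thermodynamic acetonide formation can join the tertiary hydroxyl only to the one flanking hydroxyl that is cis to it (a trans-fused dioxolane on a cyclopentene is not viable), which re-creates the quaternary stereocentre in defined form and leaves exactly the carbinol cis to the dithianyl group free for DMAP-catalysed acetylation.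

Step 5
Reactants: 7 (3aR,4R,6aR)-3a-(1,3-dithian-2-yl)-2,2-dimethyl-4,6a-dihydro-3aH-cyclopenta[d][1,3]dioxol-4-yl acetate
Product: 8 (3aR,4R,6aR)-3a-formyl-2,2-dimethyl-4,6a-dihydro-3aH-cyclopenta[d][1,3]dioxol-4-yl acetate
Conditions: PhI(OCOCF3)2, NaHCO3, MeCN/H2O (9:1), 0 °C
Reagents that add atoms: water, O
Why: Oxidative dethioacetalisation by the iodine reagent (sulfur activation, thionium ion, capture by water) releases the aldehyde under buffered, nearly neutral conditions that leave acetate, acetonide and alkene alone; the aldehyde has no α-hydrogen, so it cannot epimerise or eliminate acetate.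

Step 6
Reactants: 8 (3aR,4R,6aR)-3a-formyl-2,2-dimethyl-4,6a-dihydro-3aH-cyclopenta[d][1,3]dioxol-4-yl acetate; 9 dodecylmagnesium bromide
Product: 11 (3aR,4R,6aR)-3a-[(1S)-1-hydroxytridecyl]-2,2-dimethyl-4,6a-dihydro-3aH-cyclopenta[d][1,3]dioxol-4-yl acetate, via dodecyltitanium triisopropoxide 10 (not isolated)
Conditions: 9, ClTi(OiPr)3, THF/Et2O, −78 to −30 °C; then 8, −78 to −10 °C; cold aq. NH4Cl
Reagents that add atoms: chlorotitanium triisopropoxide, CC(C)O[Ti](Cl)(OC(C)C)OC(C)C (titanium and isopropoxide groups of 10 only; nothing in 11)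
Why: Transmetalation of 9 with ClTi(OiPr)3 gives the monomeric alkyltitanium 10, which adds its dodecyl group to the aldehyde through a four-centre transition state; this is the chemoselective carbonyl addition of alkyltitanium triisopropoxides, and no ring is closed. Reagent 10 is too weak a Lewis acid to chelate, so the aldehyde should react in the Felkin–Anh (Cornforth) arrangement with the C3a–O3 bond anti to the forming bond and the carbonyl dipole turned away from O3. The two flanks of C3a then differ sharply: C4 holds its acetoxy group on the same face as the formyl group and C6a holds only hydrogen there, so the dodecyl group should come in past C6a and set the new carbinol centre as (1S), the anti relationship to O3 found in the target. The step needs aldehyde-over-ester chemoselectivity and one carbonyl face; the first rests on the inertness of RTi(OiPr)3 toward esters, the second on the rigid cis-fused bicycle with its quaternary carbon. Low temperature and a cold quench are meant to keep the new titanium alkoxide from taking over the neighbouring acetyl group.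

Step 7
Reactants: 11 (3aR,4R,6aR)-3a-[(1S)-1-hydroxytridecyl]-2,2-dimethyl-4,6a-dihydro-3aH-cyclopenta[d][1,3]dioxol-4-yl acetate
Product: 12 (1R,4R,5R)-4,5-dihydroxy-5-[(1S)-1-hydroxytridecyl]cyclopent-2-en-1-yl acetate
Conditions: TFA/H2O (9:1), CH2Cl2, 0 °C
Reagents that add atoms: none
Why: Acid-catalysed acetal hydrolysis; the acetate resists cold aqueous acid and the absence of base suppresses migration of the acetyl group to the neighbouring hydroxyls.

Step 8
Reactants: 12 (1R,4R,5R)-4,5-dihydroxy-5-[(1S)-1-hydroxytridecyl]cyclopent-2-en-1-yl acetate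
Product: 13 (1R,5S)-5-hydroxy-5-[(1S)-1-hydroxytridecyl]-4-oxocyclopent-2-en-1-yl acetate
Conditions: MnO2 (activated), CH2Cl2, rt
Reagents that add atoms: none
Why: Chemoselective MnO2 oxidation of the allylic secondary alcohol (the saturated side-chain carbinol and the tertiary alcohol are not oxidised) gives the enone and completes the 1,3-carbonyl transposition without touching a stereocentre.

**Compound list**

1 | (3aR,6aR)-2,2-dimethyl-3a,6a-dihydro-4H-cyclopenta[d][1,3]dioxol-4-one (enone derived from D-ribose) | O=C1C=C[C@H]2OC(C)(C)O[C@@H]12 | starting material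
2 | cross-conjugated trimethylsilyl dienol ether of 1 (C3a=C4 and C5=C6 double bonds, OSiMe3 on C4, 6aR) | C[Si](C)(C)OC1=C2OC(C)(C)O[C@@H]2C=C1 | intermediate (not isolated)
3 | (3aR,6aR)-3a-(1,3-dithian-2-yl)-2,2-dimethyl-3a,6a-dihydro-4H-cyclopenta[d][1,3]dioxol-4-one | O=C1C=C[C@H]2OC(C)(C)O[C@@]12C1SCCCS1 | intermediate
4 | (4R,5R)-5-(1,3-dithian-2-yl)-4,5-dihydroxycyclopent-2-en-1-one (hydroxyls cis) | O=C1C=C[C@@H](O)[C@]1(O)C1SCCCS1 | intermediate
5 | (1R,3R)-2-(1,3-dithian-2-yl)cyclopent-4-ene-1,2,3-triol (flanking hydroxyls trans; C2 is not stereogenic) | O[C@@H]1C=C[C@@H](O)C1(O)C1SCCCS1 | intermediate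
6 | (3aS,4R,6aR)-3a-(1,3-dithian-2-yl)-2,2-dimethyl-4,6a-dihydro-3aH-cyclopenta[d][1,3]dioxol-4-ol (4-OH cis to the dithianyl group) | O[C@@H]1C=C[C@H]2OC(C)(C)O[C@@]12C1SCCCS1 | intermediate (not isolated)
7 | (3aR,4R,6aR)-3a-(1,3-dithian-2-yl)-2,2-dimethyl-4,6a-dihydro-3aH-cyclopenta[d][1,3]dioxol-4-yl acetate | CC(=O)O[C@@H]1C=C[C@H]2OC(C)(C)O[C@@]12C1SCCCS1 | intermediate
8 | (3aR,4R,6aR)-3a-formyl-2,2-dimethyl-4,6a-dihydro-3aH-cyclopenta[d][1,3]dioxol-4-yl acetate | CC(=O)O[C@@H]1C=C[C@H]2OC(C)(C)O[C@@]12C=O | intermediate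
9 | dodecylmagnesium bromide | CCCCCCCCCCCC[Mg]Br | starting material
10 | dodecyltitanium triisopropoxide | CCCCCCCCCCCC[Ti](OC(C)C)(OC(C)C)OC(C)C | intermediate (not isolated)
11 | (3aR,4R,6aR)-3a-[(1S)-1-hydroxytridecyl]-2,2-dimethyl-4,6a-dihydro-3aH-cyclopenta[d][1,3]dioxol-4-yl acetate | CC(=O)O[C@@H]1C=C[C@H]2OC(C)(C)O[C@@]12[C@@H](O)CCCCCCCCCCCC | intermediate
12 | (1R,4R,5R)-4,5-dihydroxy-5-[(1S)-1-hydroxytridecyl]cyclopent-2-en-1-yl acetate | CC(=O)O[C@@H]1C=C[C@@H](O)[C@]1(O)[C@@H](O)CCCCCCCCCCCC | intermediate
13 | (1R,5S)-5-hydroxy-5-[(1S)-1-hydroxytridecyl]-4-oxocyclopent-2-en-1-yl acetate, that is (4R,5S)-4-acetoxy-5-hydroxy-5-[(1S)-1-hydroxytridecyl]cyclopent-2-en-1-one | CCCCCCCCCCCC[C@H](O)[C@@]1(O)C(=O)C=C[C@H]1OC(C)=O | target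

Total steps: 8. Longest linear sequence: 8 steps (1 to 13).

**Steps most likely to fail**

Step 6. The addition may show poor facial selectivity at the neopentyl aldehyde, or be slow enough for the new alkoxide to take over the neighbouring acetyl group. The fallback sets out from 8 and sets the carbinol centre by reduction instead of addition. Addition of 9 itself (Et2O, −78 °C) without regard to selectivity should give 11 mixed with its side-chain epimer, (3aR,4R,6aR)-3a-[(1R)-1-hydroxytridecyl]-2,2-dimethyl-4,6a-dihydro-3aH-cyclopenta[d][1,3]dioxol-4-yl acetate F1. Dess–Martin oxidation of the mixture should converge on the ketone (3aR,4R,6aR)-2,2-dimethyl-3a-tridecanoyl-4,6a-dihydro-3aH-cyclopenta[d][1,3]dioxol-4-yl acetate F2. Reduction of F2 with Zn(BH4)2 (Et2O, −30 °C) under chelation control, with zinc bridging the ketone oxygen and O3 and hydride arriving from the C6a flank, should give the same anti relationship and return to the route at 11.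

Step 1. The silyloxydiene may undergo a 1,5-hydrogen shift or dimerise before it is alkylated, or the cation may attack the fully substituted carbon too slowly. The fallback sets out from 1 and builds the masked formyl group in stages. The lithium enolate (LiN(SiMe3)2, THF, −78 °C) is trapped with monomeric formaldehyde to give (3aR,6aR)-3a-(hydroxymethyl)-2,2-dimethyl-3a,6a-dihydro-4H-cyclopenta[d][1,3]dioxol-4-one F3. Dess–Martin oxidation should give the non-enolisable keto aldehyde (3aS,6aR)-2,2-dimethyl-4-oxo-4,6a-dihydro-3aH-cyclopenta[d][1,3]dioxole-3a-carbaldehyde F4. Chemoselective dithioacetalisation of the aldehyde (propane-1,3-dithiol, Zn(OTf)2, CH2Cl2, 0 °C) returns to the route at 3.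

Step 8. The vicinal diol may be cleaved oxidatively, or the side-chain carbinol may compete in the allylic oxidation. The fallback sets out from 11 and masks the side-chain hydroxyl before the diol is released. Silylation (tBuMe2SiOTf, 2,6-lutidine) gives the tert-butyldimethylsilyl ether of 11 at the side-chain hydroxyl F5. Acetonide hydrolysis with 80% aqueous AcOH, chosen to spare the hindered silyl ether, gives the tert-butyldimethylsilyl ether of 12 at the side-chain hydroxyl F6. IBX (EtOAc, 70 °C) oxidises the only remaining secondary alcohol to the α-ketol without C–C cleavage and gives the tert-butyldimethylsilyl ether of 13 at the side-chain hydroxyl F7. HF·pyridine (THF, 0 °C) then returns to the route at 13.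

**Further compounds**

F1 | step 6 | (3aR,4R,6aR)-3a-[(1R)-1-hydroxytridecyl]-2,2-dimethyl-4,6a-dihydro-3aH-cyclopenta[d][1,3]dioxol-4-yl acetate | CC(=O)O[C@@H]1C=C[C@H]2OC(C)(C)O[C@@]12[C@H](O)CCCCCCCCCCCC
F2 | step 6 | (3aR,4R,6aR)-2,2-dimethyl-3a-tridecanoyl-4,6a-dihydro-3aH-cyclopenta[d][1,3]dioxol-4-yl acetate | CC(=O)O[C@@H]1C=C[C@H]2OC(C)(C)O[C@@]12C(=O)CCCCCCCCCCCC
F3 | step 1 | (3aR,6aR)-3a-(hydroxymethyl)-2,2-dimethyl-3a,6a-dihydro-4H-cyclopenta[d][1,3]dioxol-4-one | O=C1C=C[C@H]2OC(C)(C)O[C@@]12CO
F4 | step 1 | (3aS,6aR)-2,2-dimethyl-4-oxo-4,6a-dihydro-3aH-cyclopenta[d][1,3]dioxole-3a-carbaldehyde | O=C1C=C[C@H]2OC(C)(C)O[C@@]12C=O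
F5 | step 8 | tert-butyldimethylsilyl ether of 11 at the side-chain hydroxyl | CC(=O)O[C@@H]1C=C[C@H]2OC(C)(C)O[C@@]12[C@@H](O[Si](C)(C)C(C)(C)C)CCCCCCCCCCCC
F6 | step 8 | tert-butyldimethylsilyl ether of 12 at the side-chain hydroxyl | CC(=O)O[C@@H]1C=C[C@@H](O)[C@]1(O)[C@@H](O[Si](C)(C)C(C)(C)C)CCCCCCCCCCCC
F7 | step 8 | tert-butyldimethylsilyl ether of 13 at the side-chain hydroxyl | CC(=O)O[C@@H]1C=CC(=O)[C@]1(O)[C@@H](O[Si](C)(C)C(C)(C)C)CCCCCCCCCCCC
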